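## Retrosynthetic overview

- Clerodane numbering is used: ring A = C1–C5/C10 (holds the C3=C4 olefin), ring B = C5–C10 (oxygenated). Disconnections: C12–C13 (Heck), the C6/C7/C8 oxygen pattern back to a 6-oxo-7-ene, C3=C4 (ring A), the C4–C5 acetyl unit, then C8–C9 and C5–C10 (Diels–Alder).
- Enabling feature: C4 is an sp2 carbon that carries only the C18 methyl and sits on the quaternary ring-fusion carbon C5, while C3 ends a three-carbon bridge from C10. C3=C4 therefore maps onto an acetyl group on C5 and a trisubstituted olefin at the end of a C10 side chain, joined by ring-closing carbonyl–olefin metathesis through a strained oxetane.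
- The second unsaturated arm of ring B (the C11 vinyl on C9, cis-1,3 to the acetyl) is a monosubstituted olefin and is blind to this event. This is why the closure is carbonyl–olefin and not olefin–olefin.
- Ring order: ring B by a catalytic enantioselective Diels–Alder reaction (sets C9 and C10), ring A by the key step, butenolide ring brought in intact at the end.

Key step: step 8

Remark: the (R)-configured oxazaborolidinium catalyst of step 3 is assumed, by analogy with its cycloadditions of 2-methylacrolein, to give the C9/C10 configuration drawn for 6.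

## Route

Step 1
Reactants: 1 5-methylhex-4-enal; 2 2-(triphenyl-λ5-phosphanylidene)propanal
Product: 3 (2E)-2,7-dimethylocta-2,6-dienal
Conditions: toluene, 90 °C
Reagents that add atoms: none
Why: Wittig olefination with a stabilised ylide should give the (E)-2-methyl-enal selectively; no stereocentre is formed.

Step 2
Reactants: 4 (4E)-hex-4-en-3-one
Product: 5 tert-butyl[(2Z,4E)-hexa-2,4-dien-3-yloxy]dimethylsilane
Conditions: t-BuMe2SiOTf, Et3N, Et2O, 0 °C
Reagents that add atoms: tert-butyldimethylsilyl trifluoromethanesulfonate, CC(C)(C)[Si](C)(C)OS(=O)(=O)C(F)(F)F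
Why: Soft enolisation and O-silylation (silyl enol ether formation) on the ethyl side should give the cross-conjugated (Z)-2-silyloxydiene with both terminal methyls in the outside positions needed for cycloaddition.

Step 3
Reactants: 3 (2E)-2,7-dimethylocta-2,6-dienal; 5 tert-butyl[(2Z,4E)-hexa-2,4-dien-3-yloxy]dimethylsilane
Product: 6 4-(tert-butyldimethylsilyloxy)-1,2,5-trimethyl-6-(4-methylpent-3-en-1-yl)cyclohex-3-ene-1-carbaldehyde
Conditions: (R)-3,3-diphenyl-1-(2-methylphenyl)hexahydropyrrolo[1,2-c][1,3,2]oxazaborole (20 mol%), HN(SO2CF3)2 (18 mol%), CH2Cl2, −78 to −40 °C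
Reagents that add atoms: none
Why: Catalytic enantioselective Diels–Alder reaction with a chiral oxazaborolidinium Lewis acid: the 2-silyloxy group directs the regiochemistry (C5–C10 and C8–C9 bonds), the (E)-geometry of 3 is transferred into the cis relationship of the C9 methyl and the C10 side chain, and the catalyst, which binds the formyl group and shields one face of the s-trans enal, sets the absolute configuration of C9 and C10.

Step 4
Reactants: 6 4-(tert-butyldimethylsilyloxy)-1,2,5-trimethyl-6-(4-methylpent-3-en-1-yl)cyclohex-3-ene-1-carbaldehyde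
Product: 7 tert-butyl{[4-ethenyl-3,4,6-trimethyl-5-(4-methylpent-3-en-1-yl)cyclohex-1-en-1-yl]oxy}dimethylsilane
Conditions: Ph3PCH3Br, KN(SiMe3)2, THF, 0 °C
Reagents that add atoms: methylenetriphenylphosphorane (from methyltriphenylphosphonium bromide), C=P(c1ccccc1)(c1ccccc1)c1ccccc1
Why: Wittig methylenation of the non-enolisable neopentyl aldehyde should give the C11 vinyl group; the silyl enol ether is inert to the ylide and no stereocentre is touched.

Step 5
Reactants: 7 tert-butyl{[4-ethenyl-3,4,6-trimethyl-5-(4-methylpent-3-en-1-yl)cyclohex-1-en-1-yl]oxy}dimethylsilane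
Product: 8 4-ethenyl-3,4,6-trimethyl-5-(4-methylpent-3-en-1-yl)cyclohex-2-en-1-one
Conditions: Pd(OAc)2 (1.05 equiv), MeCN, 23 °C
Reagents that add atoms: none
Why: Saegusa–Ito oxidation: the regiodefined silyl enol ether should pass through a palladium enolate and lose the C8 hydrogen by β-hydride elimination, giving the C7=C8 enone and erasing the temporary C8 stereocentre.

Step 6
Reactants: 8 4-ethenyl-3,4,6-trimethyl-5-(4-methylpent-3-en-1-yl)cyclohex-2-en-1-one
Product: 9 4-ethenyl-6-(1-hydroxyethyl)-3,4,6-trimethyl-5-(4-methylpent-3-en-1-yl)cyclohex-2-en-1-one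
Conditions: LiN(i-Pr)2, THF, −78 °C; CH3CHO; AcOH, −78 °C
Reagents that add atoms: acetaldehyde, CC=O
Why: Kinetic aldol addition: deprotonation at the α′ carbon C5 and attack on acetaldehyde from the face opposite the adjacent C10 side chain should create the C5 quaternary centre with the C19 methyl cis to that chain; the carbinol centre is removed in step 7.

Step 7
Reactants: 9 4-ethenyl-6-(1-hydroxyethyl)-3,4,6-trimethyl-5-(4-methylpent-3-en-1-yl)cyclohex-2-en-1-one
Product: 10 6-acetyl-4-ethenyl-3,4,6-trimethyl-5-(4-methylpent-3-en-1-yl)cyclohex-2-en-1-one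
Conditions: Dess–Martin periodinane, NaHCO3, CH2Cl2, 0 to 23 °C
Reagents that add atoms: none
Why: Dess–Martin oxidation of the secondary alcohol should give the non-enolisable 2,2-disubstituted 1,3-diketone under neutral conditions that exclude retro-aldol cleavage.

Step 8
Reactants: 10 6-acetyl-4-ethenyl-3,4,6-trimethyl-5-(4-methylpent-3-en-1-yl)cyclohex-2-en-1-one
Product: 12 4-ethenyl-3,4,8,8a-tetramethyl-4a,5,6,8a-tetrahydronaphthalen-1(4H)-one, via tricyclic oxetane 11 (not isolated)
Conditions: FeCl3 (10 mol%), ClCH2CH2Cl, 23 °C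
Reagents that add atoms: none
Why: FeCl3 (a trivalent iron Lewis acid), held by the 1,3-dicarbonyl unit, activates the acetyl C=O, and the tethered trisubstituted olefin adds through its less substituted carbon C3 to the carbonyl carbon C4 in an asynchronous [2+2] cycloaddition to oxetane 11; retro-[2+2] opening in the other sense then releases acetone and the C3=C4 double bond. The closest known reaction type is the iron-catalysed ring-closing carbonyl–olefin metathesis of α-quaternary β-dicarbonyl ketones that carry prenyl-type olefins. Ring A is closed by C3–C4 bond formation in a 6-exo mode with respect to both π-bonds, the oxetane being a transient four-membered ring closed by the O–C bond. No new stereocentre persists: the two oxetane centres are destroyed on cycloreversion, and the trans ring fusion follows from the C5 and C10 configurations set in steps 6 and 3, whose two ring-forming substituents can both lie equatorial. The step needs the acetyl carbonyl to react rather than the enone carbonyl (which would require a bridgehead olefin), the trisubstituted olefin rather than the C11 vinyl group (a monosubstituted olefin cannot stabilise the developing positive charge), and metathesis rather than the carbonyl-ene pathway; loss of volatile acetone should drive it forward.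

Step 9
Reactants: 12 4-ethenyl-3,4,8,8a-tetramethyl-4a,5,6,8a-tetrahydronaphthalen-1(4H)-one
Product: 13 2,3-epoxy-4-ethenyl-3,4,8,8a-tetramethyl-2,3,4a,5,6,8a-hexahydronaphthalen-1(4H)-one
Conditions: H2O2 (30% aq.), NaOH (20 mol%), MeOH, 0 to 23 °C
Reagents that add atoms: hydrogen peroxide, OO
Why: Weitz–Scheffer nucleophilic epoxidation is specific for the electron-poor enone olefin, and axial attack of hydroperoxide at C8 on the face opposite the axial C20 methyl should place the C8–O bond on the lower face.

Step 10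
Reactants: 13 2,3-epoxy-4-ethenyl-3,4,8,8a-tetramethyl-2,3,4a,5,6,8a-hexahydronaphthalen-1(4H)-one
Product: 14 4-ethenyl-3-hydroxy-3,4,8,8a-tetramethyl-3,4,4a,5,6,8a-hexahydronaphthalen-1(2H)-one
Conditions: SmI2, THF/MeOH, −90 °C
Reagents that add atoms: none
Why: Single-electron reductive opening of the α,β-epoxy ketone (ketyl formation, then cleavage of the Cα–O bond) should give the β-hydroxy ketone with the C8 carbinol configuration retained.

Step 11
Reactants: 14 4-ethenyl-3-hydroxy-3,4,8,8a-tetramethyl-3,4,4a,5,6,8a-hexahydronaphthalen-1(2H)-one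
Product: 15 {[4-ethenyl-3,4,8,8a-tetramethyl-3-(trimethylsilyloxy)-3,4,4a,5,6,8a-hexahydronaphthalen-1-yl]oxy}trimethylsilane
Conditions: Me3SiOTf, Et3N, CH2Cl2, 0 °C
Reagents that add atoms: trimethylsilyl trifluoromethanesulfonate, C[Si](C)(C)OS(=O)(=O)C(F)(F)F
Why: Soft enolisation with silyl triflate (silyl enol ether formation) can only occur toward C7 because C5 is quaternary, and silylation of the tertiary hydroxyl blocks retro-aldol cleavage.

Step 12
Reactants: 15 {[4-ethenyl-3,4,8,8a-tetramethyl-3-(trimethylsilyloxy)-3,4,4a,5,6,8a-hexahydronaphthalen-1-yl]oxy}trimethylsilane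
Product: 16 4-ethenyl-2,3-dihydroxy-3,4,8,8a-tetramethyl-3,4,4a,5,6,8a-hexahydronaphthalen-1(2H)-one
Conditions: dimethyldioxirane (1.05 equiv), acetone/CH2Cl2, −78 °C; then aq. citric acid, THF, 23 °C
Reagents that add atoms: dimethyldioxirane, CC1(C)OO1
Why: Rubottom oxidation: the electron-rich silyl enol ether should be oxidised much faster than the other olefins, from the face opposite the two syn-axial methyls (C19, C20), which places the C7 hydroxyl equatorial, also the thermodynamically preferred α-ketol epimer.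

Step 13
Reactants: 16 4-ethenyl-2,3-dihydroxy-3,4,8,8a-tetramethyl-3,4,4a,5,6,8a-hexahydronaphthalen-1(2H)-one
Product: 17 4-ethenyl-3-hydroxy-3,4,8,8a-tetramethyl-1-oxo-1,2,3,4,4a,5,6,8a-octahydronaphthalen-2-yl 2-methylpropanoate
Conditions: i-PrCOCl, pyridine, DMAP (10 mol%), CH2Cl2, 0 °C
Reagents that add atoms: 2-methylpropanoyl chloride, CC(C)C(Cl)=O
Why: DMAP-catalysed acylation should esterify only the secondary C7 hydroxyl, the tertiary C8 hydroxyl being too hindered.

Step 14
Reactants: 17 4-ethenyl-3-hydroxy-3,4,8,8a-tetramethyl-1-oxo-1,2,3,4,4a,5,6,8a-octahydronaphthalen-2-yl 2-methylpropanoate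
Product: 18 4-ethenyl-1,3-dihydroxy-3,4,8,8a-tetramethyl-1,2,3,4,4a,5,6,8a-octahydronaphthalen-2-yl 2-methylpropanoate
Conditions: Me4NBH(OAc)3, MeCN/AcOH, −20 °C
Reagents that add atoms: none
Why: Hydroxyl-directed triacetoxyborohydride reduction: the axial C8 hydroxyl binds boron and delivers hydride to the lower face of the C6 ketone, which should give the 1,3-anti, equatorial C6 alcohol trans to the C7 ester.

Step 15
Reactants: 18 4-ethenyl-1,3-dihydroxy-3,4,8,8a-tetramethyl-1,2,3,4,4a,5,6,8a-octahydronaphthalen-2-yl 2-methylpropanoate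
Product: 19 1-acetoxy-4-ethenyl-3-hydroxy-3,4,8,8a-tetramethyl-1,2,3,4,4a,5,6,8a-octahydronaphthalen-2-yl 2-methylpropanoate
Conditions: Ac2O, pyridine, DMAP (10 mol%), CH2Cl2, 23 °C
Reagents that add atoms: acetic anhydride, CC(=O)OC(C)=O
Why: DMAP-catalysed acetylation should take place at the secondary C6 hydroxyl only, the tertiary C8 hydroxyl staying free.

Step 16
Reactants: 19 1-acetoxy-4-ethenyl-3-hydroxy-3,4,8,8a-tetramethyl-1,2,3,4,4a,5,6,8a-octahydronaphthalen-2-yl 2-methylpropanoate; 20 4-bromofuran-2(5H)-one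
Product: 21 6-acetoxy-8-hydroxy-7-(2-methylpropanoyloxy)cleroda-3,11E,13-trien-15,16-olide (CNP0207114.1)
Conditions: Pd(OAc)2 (10 mol%), P(o-tol)3 (20 mol%), Et3N, DMF, 80 °C
Reagents that add atoms: none
Why: Mizoroki–Heck reaction: oxidative addition of the bromobutenolide to zerovalent palladium, insertion at the terminal carbon of the vinyl group on quaternary C9 (no allylic hydrogen, so no chain walking) and syn β-hydride elimination should give the (11E)-diene.

## Compound list

1 | 5-methylhex-4-enal | CC(C)=CCCC=O | starting material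
2 | 2-(triphenyl-λ5-phosphanylidene)propanal | CC(C=O)=P(c1ccccc1)(c1ccccc1)c1ccccc1 | starting material
3 | (2E)-2,7-dimethylocta-2,6-dienal | CC(C)=CCC/C=C(\C)C=O | intermediate
4 | (4E)-hex-4-en-3-one | C/C=C/C(=O)CC | starting material
5 | tert-butyl[(2Z,4E)-hexa-2,4-dien-3-yloxy]dimethylsilane | C/C=C(\O[Si](C)(C)C(C)(C)C)/C=C/C | intermediate
6 | 4-(tert-butyldimethylsilyloxy)-1,2,5-trimethyl-6-(4-methylpent-3-en-1-yl)cyclohex-3-ene-1-carbaldehyde; formyl trans to the C6 side chain, the three methyls and the side chain on one ring face (formyl-exo adduct; the 2- and 5-methyl centres are erased in steps 5 and 6) | C[C@H]1C(O[Si](C)(C)C(C)(C)C)=C[C@@H](C)[C@](C)(C=O)[C@H]1CCC=C(C)C | intermediate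
7 | tert-butyl{[4-ethenyl-3,4,6-trimethyl-5-(4-methylpent-3-en-1-yl)cyclohex-1-en-1-yl]oxy}dimethylsilane; same relative configuration as 6 | C[C@H]1C(O[Si](C)(C)C(C)(C)C)=C[C@@H](C)[C@](C)(C=C)[C@H]1CCC=C(C)C | intermediate
8 | 4-ethenyl-3,4,6-trimethyl-5-(4-methylpent-3-en-1-yl)cyclohex-2-en-1-one; 4-methyl cis to the 5-side chain, 6-methyl as drawn (epimerisable, erased in step 6) | C[C@H]1C(=O)C=C(C)[C@](C)(C=C)[C@H]1CCC=C(C)C | intermediate
9 | 4-ethenyl-6-(1-hydroxyethyl)-3,4,6-trimethyl-5-(4-methylpent-3-en-1-yl)cyclohex-2-en-1-one; hydroxyethyl trans to the 5-side chain, 4- and 6-methyls cis to it, both carbinol epimers | CC(O)[C@]1(C)C(=O)C=C(C)[C@](C)(C=C)[C@H]1CCC=C(C)C | intermediate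
10 | 6-acetyl-4-ethenyl-3,4,6-trimethyl-5-(4-methylpent-3-en-1-yl)cyclohex-2-en-1-one; acetyl trans to the 5-side chain | CC(=O)[C@]1(C)C(=O)C=C(C)[C@](C)(C=C)[C@H]1CCC=C(C)C | intermediate
11 | tricyclic oxetane, the [2+2] adduct of the acetyl C=O of 10 with its side-chain olefin (2,2-dimethyloxetane fused across C3–C4; the two new oxetane carbons are left undefined) | O=C1C=C(C)[C@](C)(C=C)[C@H]2CCC3C(C)(C)OC3(C)[C@]12C | intermediate
12 | 4-ethenyl-3,4,8,8a-tetramethyl-4a,5,6,8a-tetrahydronaphthalen-1(4H)-one; trans ring fusion (4a-H trans to 8a-methyl), 4-methyl cis to 8a-methyl | O=C1C=C(C)[C@](C)(C=C)[C@H]2CCC=C(C)[C@]12C | intermediate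
13 | 2,3-epoxy-4-ethenyl-3,4,8,8a-tetramethyl-2,3,4a,5,6,8a-hexahydronaphthalen-1(4H)-one; epoxide oxygen trans to the 4- and 8a-methyls | O=C1[C@@H]2O[C@]2(C)[C@](C)(C=C)[C@H]3CCC=C(C)[C@]13C | intermediate
14 | 4-ethenyl-3-hydroxy-3,4,8,8a-tetramethyl-3,4,4a,5,6,8a-hexahydronaphthalen-1(2H)-one; 3-hydroxyl trans to the 4- and 8a-methyls | O=C1C[C@](C)(O)[C@](C)(C=C)[C@H]2CCC=C(C)[C@]12C | intermediate
15 | {[4-ethenyl-3,4,8,8a-tetramethyl-3-(trimethylsilyloxy)-3,4,4a,5,6,8a-hexahydronaphthalen-1-yl]oxy}trimethylsilane | C[Si](C)(C)OC1=C[C@](C)(O[Si](C)(C)C)[C@](C)(C=C)[C@H]2CCC=C(C)[C@]12C | intermediate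
16 | 4-ethenyl-2,3-dihydroxy-3,4,8,8a-tetramethyl-3,4,4a,5,6,8a-hexahydronaphthalen-1(2H)-one; 2- and 3-hydroxyls cis, both trans to the 4- and 8a-methyls | O=C1[C@H](O)[C@](C)(O)[C@](C)(C=C)[C@H]2CCC=C(C)[C@]12C | intermediate
17 | 4-ethenyl-3-hydroxy-3,4,8,8a-tetramethyl-1-oxo-1,2,3,4,4a,5,6,8a-octahydronaphthalen-2-yl 2-methylpropanoate | O=C1[C@H](OC(=O)C(C)C)[C@](C)(O)[C@](C)(C=C)[C@H]2CCC=C(C)[C@]12C | intermediate
18 | 4-ethenyl-1,3-dihydroxy-3,4,8,8a-tetramethyl-1,2,3,4,4a,5,6,8a-octahydronaphthalen-2-yl 2-methylpropanoate; 1-hydroxyl trans to the 2-ester, cis to the 8a-methyl | O[C@H]1[C@H](OC(=O)C(C)C)[C@](C)(O)[C@](C)(C=C)[C@H]2CCC=C(C)[C@]12C | intermediate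
19 | 1-acetoxy-4-ethenyl-3-hydroxy-3,4,8,8a-tetramethyl-1,2,3,4,4a,5,6,8a-octahydronaphthalen-2-yl 2-methylpropanoate | CC(=O)O[C@H]1[C@H](OC(=O)C(C)C)[C@](C)(O)[C@](C)(C=C)[C@H]2CCC=C(C)[C@]12C | intermediate
20 | 4-bromofuran-2(5H)-one | O=C1C=C(Br)CO1 | starting material
21 | 6-acetoxy-8-hydroxy-7-(2-methylpropanoyloxy)cleroda-3,11E,13-trien-15,16-olide (CNP0207114.1) | CC(=O)O[C@H]1[C@H](OC(=O)C(C)C)[C@](C)(O)[C@](C)(/C=C/C2=CC(=O)OC2)[C@H]2CCC=C(C)[C@]12C | target

## Step count

Total: 16 steps. Longest linear sequence: 15 steps (steps 1 and 3–16, from aldehyde 1); step 2 is a one-step branch.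

## Steps most likely to fail

1. Step 8 (ring-closing carbonyl–olefin metathesis). The Lewis acid may be tied up by the 1,3-dicarbonyl unit without turnover, or the ionised intermediate may be drained by the carbonyl-ene pathway (proton loss to a homoallylic tertiary alcohol) before it collapses to oxetane 11. The fallback replaces metathesis by reductive carbonyl coupling. It sets out from 10: the electron-rich trisubstituted side-chain olefin is cleaved selectively (OsO4 cat., N-methylmorpholine N-oxide, acetone/water; then NaIO4) to 3-(2-acetyl-6-ethenyl-2,5,6-trimethyl-3-oxocyclohex-4-en-1-yl)propanal F1. An intramolecular McMurry coupling of the aldehyde with the acetyl ketone (TiCl3(DME)1.5, Zn–Cu couple, DME, slow addition at reflux) should then form the same C3=C4 bond, six-ring closure outrunning intermolecular coupling of the enone, and the sequence comes back to the route at 12.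

2. Step 6 (quaternisation of C5). Deprotonation may take place at the γ-methyl instead of the hindered α′ methine, the lithium aldolate may revert, or the electrophile may approach the wrong face. The fallback separates enolate formation from C–C bond formation. It sets out from 8: LiN(i-Pr)2 and Me3SiCl in THF at −78 °C give {[4-ethenyl-2,4,5-trimethyl-3-(4-methylpent-3-en-1-yl)cyclohexa-1,5-dien-1-yl]oxy}trimethylsilane F2, whose constitution can be checked before use. A Mukaiyama aldol addition to acetaldehyde (TiCl4, CH2Cl2, −78 °C; open transition state, irreversible) should then give the same adduct, and the sequence comes back to the route at 9.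

3. Step 16 (Heck coupling). Migratory insertion at the vinyl group on the quaternary C9 may be slow, so that base-induced degradation of the bromobutenolide or palladium black formation takes over. The fallback divides the coupling into a metathesis and a cross-coupling. It sets out from 19: olefin cross-metathesis with 4,4,5,5-tetramethyl-2-vinyl-1,3,2-dioxaborolane (second-generation Hoveyda–Grubbs catalyst, CH2Cl2, 40 °C; the ring A trisubstituted olefin is inert) should give 1-acetoxy-3-hydroxy-3,4,8,8a-tetramethyl-4-[(E)-2-(4,4,5,5-tetramethyl-1,3,2-dioxaborolan-2-yl)ethenyl]-1,2,3,4,4a,5,6,8a-octahydronaphthalen-2-yl 2-methylpropanoate F3. Suzuki–Miyaura coupling of F3 with 20 (Pd(PPh3)4, K3PO4, THF/water, 50 °C) comes back to the route at 21.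

Further compounds
F1 | step 8 | 3-(2-acetyl-6-ethenyl-2,5,6-trimethyl-3-oxocyclohex-4-en-1-yl)propanal | CC(=O)[C@]1(C)C(=O)C=C(C)[C@](C)(C=C)[C@H]1CCC=O
F2 | step 6 | {[4-ethenyl-2,4,5-trimethyl-3-(4-methylpent-3-en-1-yl)cyclohexa-1,5-dien-1-yl]oxy}trimethylsilane | CC1=C(O[Si](C)(C)C)C=C(C)[C@](C)(C=C)[C@H]1CCC=C(C)C
F3 | step 16 | 1-acetoxy-3-hydroxy-3,4,8,8a-tetramethyl-4-[(E)-2-(4,4,5,5-tetramethyl-1,3,2-dioxaborolan-2-yl)ethenyl]-1,2,3,4,4a,5,6,8a-octahydronaphthalen-2-yl 2-methylpropanoate | CC(=O)O[C@H]1[C@H](OC(=O)C(C)C)[C@](C)(O)[C@](C)(/C=C/B2OC(C)(C)C(C)(C)O2)[C@H]2CCC=C(C)[C@]12C
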